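**Retrosynthetic overview**
- Last C–C bond: C4–CH2OH, by addition of the hydroxymethyl radical from methanol to a 5-aryl-2,5-dihydrofuran-3-yl aryl ketone, anti to the aryl group; desilylation with base equilibration of the α-keto centre then gives the all-trans target.
- The enone comes from the saturated 5-aryl-3-aroyloxolane by selenoxide dehydrogenation, which deliberately erases the labile α-keto centre.
- Key disconnection: the aryl–C5 bond, made by enantioselective photo-HAT/nickel α-oxy C(sp3)–H arylation of a 3-aroyloxolane with the silylated guaiacyl bromide; this radical cross-coupling sets the only reagent-controlled stereocentre.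
- The 3-aroyloxolane comes from oxolane-3-carboxylic acid and 2,6-dimethoxyphenol (acylation/Fries); the arenes come from catechol (O-methylation, bromination, silylation) and resorcinol (O-methylation, ortho-lithiation/borylation/oxidation).
- Ring order: no ring is built; the oxolane is carried intact from oxolane-3-carboxylic acid and the two benzene rings from catechol and resorcinol.

Assumption and shorthand: the ligand antipode in step 8 is chosen empirically so that C5 becomes S; TIPS = tri(propan-2-yl)silyl; oxolane locants are O1, C2, C3 (acyl), C4, C5 (aryl).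

**Step 1**
Reactants: 1 benzene-1,2-diol (catechol)
Product: 2 2-methoxyphenol
Conditions: MeI (1.0 equiv), K2CO3 (1.0 equiv), acetone, reflux
Reagents that add atoms: iodomethane, CI
Why: Williamson ether synthesis; with one equivalent of base and MeI the more acidic catechol monoanion is alkylated preferentially, and the diether and unreacted diol are removed by extraction and distillation.

**Step 2**
Reactants: 2 2-methoxyphenol
Product: 3 4-bromo-2-methoxyphenol
Conditions: NBS (1.0 equiv), MeCN, 0 °C → rt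
Reagents that add atoms: N-bromosuccinimide, O=C1CCC(=O)N1Br
Why: electrophilic aromatic bromination; the free OH is the dominant director, so bromine enters para to it.

**Step 3**
Reactants: 3 4-bromo-2-methoxyphenol
Product: 4 (4-bromo-2-methoxyphenoxy)tri(propan-2-yl)silane
Conditions: i-Pr3SiCl, imidazole, DMF, rt
Reagents that add atoms: chlorotri(propan-2-yl)silane, CC(C)[Si](Cl)(C(C)C)C(C)C
Why: imidazole-promoted O-silylation; the TIPS ether masks the radical-quenching phenol and tolerates base, HAT photocatalysis and lithium amides.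

**Step 4**
Reactants: 5 benzene-1,3-diol (resorcinol)
Product: 6 1,3-dimethoxybenzene
Conditions: MeI (2.5 equiv), K2CO3 (2.5 equiv), acetone, reflux
Reagents that add atoms: iodomethane, CI
Why: double Williamson O-methylation of the diphenol.

**Step 5**
Reactants: 6 1,3-dimethoxybenzene
Product: 9 2,6-dimethoxyphenol, via (2,6-dimethoxyphenyl)lithium 7 (not isolated), via lithium (2,6-dimethoxyphenyl)trimethoxyborate 8 (not isolated)
Conditions: n-BuLi, THF, 0 °C → rt; B(OMe)3, −78 °C → rt; 30% H2O2, AcOH, 0 °C → rt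
Reagents that add atoms: hydrogen peroxide, OO
Why: directed ortho-metalation at C2 between the two methoxy groups, borylation and oxidative C–B to C–O conversion install the third ring oxygen regiospecifically.

**Step 6**
Reactants: 9 2,6-dimethoxyphenol; 10 oxolane-3-carboxylic acid (racemic)
Product: 12 (4-hydroxy-3,5-dimethoxyphenyl)(oxolan-3-yl)methanone, via 2,6-dimethoxyphenyl oxolane-3-carboxylate 11 (not isolated)
Conditions: CF3SO3H (neat), 0 → 60 °C
Reagents that add atoms: none
Why: Friedel–Crafts acylation through O-acylation and Fries rearrangement in superacid; both positions ortho to oxygen carry OMe, so the acyl group ends up para to OH, as in bromination and formylation of this phenol.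

**Step 7**
Reactants: 12 (4-hydroxy-3,5-dimethoxyphenyl)(oxolan-3-yl)methanone
Product: 13 [3,5-dimethoxy-4-(TIPSO)phenyl](oxolan-3-yl)methanone (racemic)
Conditions: i-Pr3SiOSO2CF3, 2,6-lutidine, CH2Cl2, 0 °C
Reagents that add atoms: tri(propan-2-yl)silyl trifluoromethanesulfonate, CC(C)[Si](OS(=O)(=O)C(F)(F)F)(C(C)C)C(C)C
Why: O-silylation of the hindered phenol with the silyl triflate; the phenol would otherwise quench the radical steps and be O-arylated by nickel.

**Step 8**
Reactants: 13 [3,5-dimethoxy-4-(TIPSO)phenyl](oxolan-3-yl)methanone; 4 (4-bromo-2-methoxyphenoxy)tri(propan-2-yl)silane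
Product: 14 [3,5-dimethoxy-4-(TIPSO)phenyl][(5S)-5-[3-methoxy-4-(TIPSO)phenyl]oxolan-3-yl]methanone (C3 epimers)
Conditions: 13 (3 equiv, excess recovered), (n-Bu4N)4[W10O32] (2 mol%), NiBr2·(MeOCH2CH2OMe) (10 mol%), C2-symmetric 4,4'-dibenzyl-4,4',5,5'-tetrahydro-2,2'-bi-1,3-oxazole (15 mol%, the antipode that furnishes (5S)-14), K3PO4, acetone, 390 nm LEDs, 10 °C
Reagents that add atoms: none
Why: Proposed new method: photoexcited decatungstate abstracts the most hydridic and least hindered α-oxy hydrogen of 13 (C5–H, γ to the carbonyl; C2–H is β to the acyl group and flanked by the substituted C3; the α-keto C3–H is polarity-mismatched), the C5 radical is captured by the chiral bis(oxazoline) aryl-nickel species formed from 4, and reductive elimination from trivalent nickel forges the aryl–C5 bond so that the ligand sets 5S whatever the configuration of the enolisable C3 (erased in step 9); closest known reaction type: decatungstate/nickel and iridium–quinuclidine/nickel α-oxy C(sp3)–H arylation of tetrahydrofuran with aryl bromides and the enantioselective bis(oxazoline)- or bis(imidazoline)-nickel photo-HAT arylations of simple oxacycles and benzylic C–H bonds.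

**Step 9**
Reactants: 14 [3,5-dimethoxy-4-(TIPSO)phenyl][(5S)-5-[3-methoxy-4-(TIPSO)phenyl]oxolan-3-yl]methanone
Product: 17 [3,5-dimethoxy-4-(TIPSO)phenyl][(5S)-5-[3-methoxy-4-(TIPSO)phenyl]-2,5-dihydrofuran-3-yl]methanone, via the 3-phenylselanyl ketone 15 (not isolated), via the selenoxide 16 (not isolated)
Conditions: LiN(i-Pr)2, THF, −78 °C; PhSeCl; then 30% H2O2, pyridine, CH2Cl2, 0 °C → rt
Reagents that add atoms: none
Why: α-selenenylation of the ketone enolate followed by Reich–Sharpless selenoxide syn-elimination; elimination avoids the oxygen-bearing C2, so the double bond forms C3=C4, while the C5 centre is untouched (near-neutral conditions avoid γ-deprotonation at C5).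

**Step 10**
Reactants: 17 [3,5-dimethoxy-4-(TIPSO)phenyl][(5S)-5-[3-methoxy-4-(TIPSO)phenyl]-2,5-dihydrofuran-3-yl]methanone; 18 methanol
Product: 19 [3,5-dimethoxy-4-(TIPSO)phenyl][(4R,5S)-4-(hydroxymethyl)-5-[3-methoxy-4-(TIPSO)phenyl]oxolan-3-yl]methanone (C3 epimers)
Conditions: (n-Bu4N)4[W10O32] (4 mol%), MeOH/MeCN 1:1, 390 nm LEDs, N2, rt
Reagents that add atoms: none
Why: Giese-type radical conjugate addition; decatungstate HAT from methanol (large excess) gives the nucleophilic hydroxymethyl radical, which adds to the enone β-carbon C4 on the face anti to the adjacent C5 aryl group (sets 4R), and back hydrogen transfer to the α-keto radical gives C3 as an epimer mixture corrected in step 11.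

**Step 11**
Reactants: 19 [3,5-dimethoxy-4-(TIPSO)phenyl][(4R,5S)-4-(hydroxymethyl)-5-[3-methoxy-4-(TIPSO)phenyl]oxolan-3-yl]methanone
Product: 20 (4-hydroxy-3,5-dimethoxyphenyl)[(3S,4R,5S)-5-(4-hydroxy-3-methoxyphenyl)-4-(hydroxymethyl)oxolan-3-yl]methanone
Conditions: n-Bu4NF, THF, 0 °C → rt; AcOH quench
Reagents that add atoms: none
Why: fluoride desilylation of both aryl silyl ethers; the basic fluoride/phenoxide medium equilibrates the enolisable C3 to the thermodynamic 3S configuration, trans to the C4 substituent, giving the all-trans target (short reaction time limits retro-oxa-Michael ring opening).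

**Compound list**
1 | benzene-1,2-diol (catechol) | Oc1ccccc1O | starting material
2 | 2-methoxyphenol | COc1ccccc1O | intermediate
3 | 4-bromo-2-methoxyphenol | COc1cc(Br)ccc1O | intermediate
4 | (4-bromo-2-methoxyphenoxy)tri(propan-2-yl)silane | COc1cc(Br)ccc1O[Si](C(C)C)(C(C)C)C(C)C | intermediate
5 | benzene-1,3-diol (resorcinol) | Oc1cccc(O)c1 | starting material
6 | 1,3-dimethoxybenzene | COc1cccc(OC)c1 | intermediate
7 | (2,6-dimethoxyphenyl)lithium | [Li]c1c(OC)cccc1OC | intermediate
8 | lithium (2,6-dimethoxyphenyl)trimethoxyborate | [Li+].CO[B-](OC)(OC)c1c(OC)cccc1OC | intermediate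
9 | 2,6-dimethoxyphenol | COc1cccc(OC)c1O | intermediate
10 | oxolane-3-carboxylic acid (racemic) | OC(=O)C1CCOC1 | starting material
11 | 2,6-dimethoxyphenyl oxolane-3-carboxylate (racemic) | COc1cccc(OC)c1OC(=O)C1CCOC1 | intermediate
12 | (4-hydroxy-3,5-dimethoxyphenyl)(oxolan-3-yl)methanone (racemic) | COc1cc(cc(OC)c1O)C(=O)C1CCOC1 | intermediate
13 | {3,5-dimethoxy-4-[tri(propan-2-yl)silyloxy]phenyl}(oxolan-3-yl)methanone (racemic) | COc1cc(cc(OC)c1O[Si](C(C)C)(C(C)C)C(C)C)C(=O)C1CCOC1 | intermediate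
14 | {3,5-dimethoxy-4-[tri(propan-2-yl)silyloxy]phenyl}[(5S)-5-{3-methoxy-4-[tri(propan-2-yl)silyloxy]phenyl}oxolan-3-yl]methanone (C3 epimers) | COc1cc([C@@H]2CC(C(=O)c3cc(OC)c(O[Si](C(C)C)(C(C)C)C(C)C)c(OC)c3)CO2)ccc1O[Si](C(C)C)(C(C)C)C(C)C | intermediate
15 | {3,5-dimethoxy-4-[tri(propan-2-yl)silyloxy]phenyl}[(5S)-5-{3-methoxy-4-[tri(propan-2-yl)silyloxy]phenyl}-3-(phenylselanyl)oxolan-3-yl]methanone (C3 epimers) | COc1cc([C@@H]2CC([Se]c3ccccc3)(C(=O)c3cc(OC)c(O[Si](C(C)C)(C(C)C)C(C)C)c(OC)c3)CO2)ccc1O[Si](C(C)C)(C(C)C)C(C)C | intermediate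
16 | [(5S)-3-(benzeneseleninyl)-5-{3-methoxy-4-[tri(propan-2-yl)silyloxy]phenyl}oxolan-3-yl]{3,5-dimethoxy-4-[tri(propan-2-yl)silyloxy]phenyl}methanone | COc1cc([C@@H]2CC([Se](=O)c3ccccc3)(C(=O)c3cc(OC)c(O[Si](C(C)C)(C(C)C)C(C)C)c(OC)c3)CO2)ccc1O[Si](C(C)C)(C(C)C)C(C)C | intermediate
17 | {3,5-dimethoxy-4-[tri(propan-2-yl)silyloxy]phenyl}[(5S)-5-{3-methoxy-4-[tri(propan-2-yl)silyloxy]phenyl}-2,5-dihydrofuran-3-yl]methanone | COc1cc([C@@H]2C=C(C(=O)c3cc(OC)c(O[Si](C(C)C)(C(C)C)C(C)C)c(OC)c3)CO2)ccc1O[Si](C(C)C)(C(C)C)C(C)C | intermediate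
18 | methanol | CO | starting material
19 | {3,5-dimethoxy-4-[tri(propan-2-yl)silyloxy]phenyl}[(4R,5S)-4-(hydroxymethyl)-5-{3-methoxy-4-[tri(propan-2-yl)silyloxy]phenyl}oxolan-3-yl]methanone (C3 epimers) | COc1cc([C@H]2OCC(C(=O)c3cc(OC)c(O[Si](C(C)C)(C(C)C)C(C)C)c(OC)c3)[C@@H]2CO)ccc1O[Si](C(C)C)(C(C)C)C(C)C | intermediate
20 | (4-hydroxy-3,5-dimethoxyphenyl)[(3S,4R,5S)-5-(4-hydroxy-3-methoxyphenyl)-4-(hydroxymethyl)oxolan-3-yl]methanone | COc1cc([C@H]2OC[C@@H](C(=O)c3cc(OC)c(O)c(OC)c3)[C@@H]2CO)ccc1O | target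

**Totals**
Total steps: 11. Longest linear sequence: 8 (steps 4 to 11, from resorcinol).

**Three steps most likely to fail, with fallbacks**

Step 8 (C–H arylation). The risks are modest enantioselectivity with a substituted oxolane used near stoichiometrically, and C5 versus C2 site selectivity. The fallback sets out from 13 and moves the stereocontrol from the catalyst to the substrate.
- Selenenylation and oxidation of 13 as in step 9 give {3,5-dimethoxy-4-[tri(propan-2-yl)silyloxy]phenyl}[3-(phenylselanyl)oxolan-3-yl]methanone F1, then its selenoxide [3-(benzeneseleninyl)oxolan-3-yl]{3,5-dimethoxy-4-[tri(propan-2-yl)silyloxy]phenyl}methanone F2, which eliminates to the achiral enone (2,5-dihydrofuran-3-yl){3,5-dimethoxy-4-[tri(propan-2-yl)silyloxy]phenyl}methanone F3.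
- Decatungstate/methanol hydroxymethylation as in step 10, then Et3N equilibration, gives racemic trans {3,5-dimethoxy-4-[tri(propan-2-yl)silyloxy]phenyl}[(3S,4R)-4-(hydroxymethyl)oxolan-3-yl]methanone F4.
- Preparative chromatography on a chiral stationary phase gives the single enantiomer {3,5-dimethoxy-4-[tri(propan-2-yl)silyloxy]phenyl}[(3S,4R)-4-(hydroxymethyl)oxolan-3-yl]methanone F5.
- Ac2O/pyridine gives [(3S,4S)-4-{3,5-dimethoxy-4-[tri(propan-2-yl)silyloxy]benzoyl}oxolan-3-yl]methyl acetate F6.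
- Arylation with 4 using an achiral ligand ((n-Bu4N)4[W10O32], NiBr2·(MeOCH2CH2OMe), 4,4'-di-tert-butyl-2,2'-bipyridine, K3PO4, 390 nm) should occur at the CH2 next to the acetoxymethyl-bearing carbon (γ to the ketone) and trans to that group. It gives [(2S,3R,4S)-4-{3,5-dimethoxy-4-[tri(propan-2-yl)silyloxy]benzoyl}-2-{3-methoxy-4-[tri(propan-2-yl)silyloxy]phenyl}oxolan-3-yl]methyl acetate F7.
- K2CO3/MeOH at 0 °C removes the acetate and the route is rejoined at 19.

Step 10 (hydroxymethyl radical addition). The risks are competing hydrogen abstraction from the doubly activated C5–H of 17, leading to aromatisation to the furan, and slow HAT from methanol. The fallback sets out from 17 and uses a polar hydroxymethyl-anion equivalent.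
- Copper-catalysed conjugate addition of i-PrOMe2SiCH2MgCl (CuBr·SMe2, THF, −78 °C), anti to the aryl group, gives {3,5-dimethoxy-4-[tri(propan-2-yl)silyloxy]phenyl}[(4S,5S)-4-{[dimethyl(propan-2-yloxy)silyl]methyl}-5-{3-methoxy-4-[tri(propan-2-yl)silyloxy]phenyl}oxolan-3-yl]methanone F8.
- Tamao oxidation (H2O2, KF, KHCO3, THF/MeOH) converts C–Si into C–OH and comes back to the route at 19; any partial loss of aryl silyl groups is harmless because step 11 follows.

Step 6 (acylation/Fries). The risks are acylation at C3 of the phenol instead of C4, and acid-mediated ether cleavage. The fallback sets out from 9, reverses the polarity of the aryl partner, and replaces steps 6 and 7.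
- NBS bromination para to OH gives 4-bromo-2,6-dimethoxyphenol F9.
- Silylation (i-Pr3SiOSO2CF3, 2,6-lutidine) gives (4-bromo-2,6-dimethoxyphenoxy)tri(propan-2-yl)silane F10.
- Bromine–lithium exchange (n-BuLi, THF, −78 °C) gives {3,5-dimethoxy-4-[tri(propan-2-yl)silyloxy]phenyl}lithium F11.
- Addition to commercial oxolane-3-carbonitrile gives lithium [{3,5-dimethoxy-4-[tri(propan-2-yl)silyloxy]phenyl}(oxolan-3-yl)methylidene]azanide F12, and cold aqueous HCl hydrolysis returns to the route at 13.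

**Further compounds**
F1 | step 8 | {3,5-dimethoxy-4-[tri(propan-2-yl)silyloxy]phenyl}[3-(phenylselanyl)oxolan-3-yl]methanone (racemic) | COc1cc(cc(OC)c1O[Si](C(C)C)(C(C)C)C(C)C)C(=O)C1([Se]c2ccccc2)CCOC1
F2 | step 8 | [3-(benzeneseleninyl)oxolan-3-yl]{3,5-dimethoxy-4-[tri(propan-2-yl)silyloxy]phenyl}methanone | COc1cc(cc(OC)c1O[Si](C(C)C)(C(C)C)C(C)C)C(=O)C1([Se](=O)c2ccccc2)CCOC1
F3 | step 8 | (2,5-dihydrofuran-3-yl){3,5-dimethoxy-4-[tri(propan-2-yl)silyloxy]phenyl}methanone | COc1cc(cc(OC)c1O[Si](C(C)C)(C(C)C)C(C)C)C(=O)C1=CCOC1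
F4 | step 8 | rac-{3,5-dimethoxy-4-[tri(propan-2-yl)silyloxy]phenyl}[(3S,4R)-4-(hydroxymethyl)oxolan-3-yl]methanone (racemic trans; one enantiomer drawn) | C1OC[C@@H](C(=O)c2cc(OC)c(O[Si](C(C)C)(C(C)C)C(C)C)c(OC)c2)[C@@H]1CO
F5 | step 8 | {3,5-dimethoxy-4-[tri(propan-2-yl)silyloxy]phenyl}[(3S,4R)-4-(hydroxymethyl)oxolan-3-yl]methanone (single enantiomer) | C1OC[C@@H](C(=O)c2cc(OC)c(O[Si](C(C)C)(C(C)C)C(C)C)c(OC)c2)[C@@H]1CO
F6 | step 8 | [(3S,4S)-4-{3,5-dimethoxy-4-[tri(propan-2-yl)silyloxy]benzoyl}oxolan-3-yl]methyl acetate | C1OC[C@@H](C(=O)c2cc(OC)c(O[Si](C(C)C)(C(C)C)C(C)C)c(OC)c2)[C@@H]1COC(C)=O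
F7 | step 8 | [(2S,3R,4S)-4-{3,5-dimethoxy-4-[tri(propan-2-yl)silyloxy]benzoyl}-2-{3-methoxy-4-[tri(propan-2-yl)silyloxy]phenyl}oxolan-3-yl]methyl acetate | COc1cc([C@H]2OC[C@@H](C(=O)c3cc(OC)c(O[Si](C(C)C)(C(C)C)C(C)C)c(OC)c3)[C@@H]2COC(C)=O)ccc1O[Si](C(C)C)(C(C)C)C(C)C
F8 | step 10 | {3,5-dimethoxy-4-[tri(propan-2-yl)silyloxy]phenyl}[(4S,5S)-4-{[dimethyl(propan-2-yloxy)silyl]methyl}-5-{3-methoxy-4-[tri(propan-2-yl)silyloxy]phenyl}oxolan-3-yl]methanone (C3 epimers) | COc1cc([C@H]2OCC(C(=O)c3cc(OC)c(O[Si](C(C)C)(C(C)C)C(C)C)c(OC)c3)[C@@H]2C[Si](C)(C)OC(C)C)ccc1O[Si](C(C)C)(C(C)C)C(C)C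
F9 | step 6 | 4-bromo-2,6-dimethoxyphenol | COc1cc(Br)cc(OC)c1O
F10 | step 6 | (4-bromo-2,6-dimethoxyphenoxy)tri(propan-2-yl)silane | COc1cc(Br)cc(OC)c1O[Si](C(C)C)(C(C)C)C(C)C
F11 | step 6 | {3,5-dimethoxy-4-[tri(propan-2-yl)silyloxy]phenyl}lithium | [Li]c1cc(OC)c(O[Si](C(C)C)(C(C)C)C(C)C)c(OC)c1
F12 | step 6 | lithium [{3,5-dimethoxy-4-[tri(propan-2-yl)silyloxy]phenyl}(oxolan-3-yl)methylidene]azanide | [Li]N=C(C1CCOC1)c1cc(OC)c(O[Si](C(C)C)(C(C)C)C(C)C)c(OC)c1
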